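## Structural features

Putraflavone is a 3',8''-linked biflavone without any stereogenic centre, in which two 5,7-dioxygenated 2-aryl-4H-chromen-4-ones are joined by one aryl–aryl bond. In the first unit (benzo ring A and pyranone ring C, O1 to C8a) O7 is methylated and O5 is free, and its ring B (C1'–C6') carries a free 4'-OH and is bonded through C3' to C8'' of the second unit. That second unit (benzo ring D and pyranone ring E, O1'' to C8a'') has free 5''- and 7''-hydroxyls and a 4-methoxyphenyl group (ring F, C1'''–C6''') at C2''. The C3'–C8'' axis has three ortho substituents (O4', O7'', C8a'') but carries no defined configuration in the target. The fragile elements are the pyranones, which hot alkali opens, and the 5''-hydroxy-8''-aryl array, which in strong acid can open and re-close on the other ortho oxygen (Wessely–Moser) and so move the aryl group to C6''. The real difficulty lies in telling six oxygens apart on an unsymmetrical dimer (two methyl ethers must stay while four phenols are set free), in making the hindered biaryl bond at C8'' and not at C6'', and in closing one pyranone late without strong acid or strong base. The key step uses the fact that O1–C2 of the 7-methoxy unit is, in oxidation level, the aryl ester of the ring B carboxylic acid, while C3 is the α-carbon of the C4 aryl ketone and can carry a triphenylphosphonium ylide, so that bonding C3 to C2 closes ring C.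

## Logic of the disconnections

18 to 17. The four O–CH2Ph bonds at O5, O4', O5'' and O7'' are cut. Every phenol has to be masked while an acid chloride and a basic ylide are handled, and a benzyl ether leaves under neutral reductive conditions, so no acid touches the 5''-hydroxy-8''-aryl flavone of 18. The demand on the forward step is that hydrogenolysis spares two pyranone C2=C3 bonds and two methyl ethers.

17 to 16. The C2=C3 bond of the 7-methoxy chromone is cut as a Wittig retron. Ring C of 17 becomes the aryl ester and the acyl-stabilised ylide of 16, which removes one ring and needs neither enolate nor acid. The forward step must make a stabilised ylide attack an ester carbonyl, so the ester has to be an aryl ester held in a six-membered arrangement, and no proton source may be present in 16.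

16 to 9 and 14 (through 15). The ester C2–O1 bond is cut. This splits 16 into two halves of comparable size that are joined far from the biaryl axis, which makes the route convergent. The forward acylation must take place on the phenolic oxygen of 14 and not on its ylide carbon, and only one ortho oxygen may be free; the benzyl ether already present in 14 secures the second point.

14 to 12, 11 and then 10 plus 2. The C3–P bond (through 13), the C3–Br bond and one O–benzyl bond are cut in turn. This takes 14 back to the symmetric 10, in which mono-benzylation can give only one product. The forward bromination of 11 must hit the methyl group and not the electron-rich nucleus, and 12 must meet the phosphine before it meets any base.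

9 to 8. The acid is traced to its methyl ester, the form that survives cross-coupling. The forward hydrolysis must leave ring E closed.

8 to 4 and 7. The C3'–C8'' biaryl bond is cut. This is the largest single simplification, since it divides 8 into a protected flavone and a benzoate. The forward coupling must join the di-ortho-substituted iodide 4 to the ortho-substituted boronate 7.

7 to 6 and then 5 plus 2. The C3'–B bond and the O4'–benzyl bond are cut, leading to the commercial 5. The borylation of 6 must tolerate the ester.

4 to 3 and then 1 plus 2. The C8''–I bond and the two O–benzyl bonds at O5'' and O7'' are cut, leading to 1, which already holds rings D, E and F with the right methyl ether. The forward iodination must go to C8'' and not C6'', which is why both phenols of 1, including the chelated 5''-OH, are alkylated first.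

## Other disconnections considered

Alternative 1: The cut runs through benzo ring D: C8''–C8a'', C6''–C7'' and C4a''–C8a'' are removed, leaving 3-ethoxycyclobut-2-en-1-one A1 and the ring B siloxyalkyne A2.
- Forward step: heating would open the four-membered ring of A1 by a 4π electrocyclic process; (2+2) addition to the alkyne of A2, a second 4π opening, 6π closure and tautomerisation should then give the arylphloroglucinol A3 with a free hydroxyl at C8a'', the silyl ether at O7'' and the ethyl ether at O5''.
- In its favour: the aryl group sits at C8'' by construction, so there is neither a halogenation regiochemistry question nor a hindered cross-coupling. On these two points it is better than the chosen plan. The three oxygens of ring D also emerge differentiated.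
- Against it: A2 would take several steps to make. After the annulation neither pyranone exists: ring E still needs acylation at C4a'' and closure, and the acetal of A3 must be unmasked and grown into the whole 7-methoxy chromone. The O5'' ethyl ether must finally be cleaved beside two methyl ethers, which only chelation-assisted Lewis acid cleavage could do, and that exposes a 5''-hydroxy-8''-aryl flavone to acid.
- Comparison: on structure it answers the C8''/C6'' problem more rigorously. On mechanism the pericyclic cascade is as well founded as the Wittig closure. On step economy it is clearly worse, since it discards the ready-made rings D, E and F of 1 and would need roughly twice as many operations.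

Alternative 2: Ring B is cut at C2'–C3' and C1'–C6', giving the 8''-(4-methoxy-2-siloxybutadienyl) flavone A4 and methyl propiolate A5.
- Forward step: a thermal (4+2) cycloaddition, in which the methoxy-bearing diene terminus C6' pairs with the ester-bearing alkyne carbon C1'; loss of methanol and of the silyl group should aromatise the adduct to the phenol ester A6.
- In its favour: the biaryl bond never has to be made by coupling at a tri-ortho-substituted centre, and the regiochemistry follows from the polarisation of both partners. A6 is one benzylation away from 8, so all later chemistry is the same; from there on the two plans are equal.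
- Against it: A4 still needs a carbon substituent at C8'', hence the same iodide 4 and the same regiochemical question. Building the oxygenated diene side chain of A4 from 4 would take three or four steps, where the chosen plan uses one borylation and one coupling. The diene terminus C3' carries a bulky di-ortho-substituted aryl group that should slow the cycloaddition, and A4 is sensitive to hydrolysis.
- Comparison: on mechanism it is the equal of a Suzuki coupling. On structure it does not remove the iodination question. It is longer by about two steps. It is an alternative to step 5, not to the ring C closure.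

Alternative 3: The C4''–C4a'' bond of ring E is cut, leading to the (Z)-3-aryloxy-3-(4-methoxyphenyl)acrylic acid A7.
- Forward step: activation with (CF3CO)2O and intramolecular Friedel–Crafts acylation at C4a'' should give the biflavone A8.
- In its favour: C4a'' is the only free position ortho to the ether oxygen, and it is activated by the para 7''-OH and the ortho 5''-methoxy group. Closure regiochemistry is therefore fixed by structure, which is equal to the single ester site of the chosen plan. The arylresorcinol A9 behind A7 is symmetric, so its oxa-Michael addition to methyl 3-(4-methoxyphenyl)propiolate A10 (followed by ester hydrolysis) cannot give regioisomers. The step loses water and not Ph3PO, so on atom economy it is better.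
- Against it: it closes the other pyranone, so the complete 5,7-dimethoxy chromone on ring B and a hindered biaryl bond to the free resorcinol A9 must exist beforehand. The enol ether of A7 must be Z. A free phenol meets a strongly acidic acylating medium. A8 carries two peri methyl ethers (O5, O5'') that must be cleaved selectively beside the O7 and O4''' methyl ethers.
- Comparison: a chelating Lewis acid could remove the benzyl ether of A8 in the same operation, so the end game is equal in step count. But it generates the 5''-hydroxy-8''-aryl flavone in acid, which is the isomerisation risk that the neutral Wittig closure and hydrogenolysis avoid. Overall step count would be similar or somewhat higher.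

Key step: step 11

Assumption: the C3'–C8'' axis is treated as configurationally undefined, since the target carries no axial descriptor.

Remark on the chemistry: the O-aroyl ylide 16 and the tetrabenzyl biflavone 17 map atom for atom onto the target, with four benzyl and two methyl ethers at the right oxygens. Three design points are built into the route:
- Both phenols of 1 are benzylated before iodination.
- The hydroxy ylide 14 is liberated and isolated before acylation.
- The acylation is run with pyridine/DMAP and a bicarbonate work-up, so that the phenolic oxygen reacts and the ylide is returned in its neutral form.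

## Route

Step 1
Reactants: 1 acacetin (5,7-dihydroxy-2-(4-methoxyphenyl)-4H-chromen-4-one); 2 benzyl bromide
Product: 3 5,7-bis(benzyloxy)-2-(4-methoxyphenyl)-4H-chromen-4-one
Conditions: BnBr (3 equiv), K2CO3, DMF, 80 °C
Reagents that add atoms: benzyl bromide (second equivalent), BrCc1ccccc1
Why: Double Williamson etherification that consumes two equivalents of benzyl bromide; the 7-OH reacts readily and the chelated 5-OH needs heat, the polar solvent and excess halide. Capping both phenols is what later steers iodination to C8''.

Step 2
Reactants: 3 5,7-bis(benzyloxy)-2-(4-methoxyphenyl)-4H-chromen-4-one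
Product: 4 5,7-bis(benzyloxy)-8-iodo-2-(4-methoxyphenyl)-4H-chromen-4-one
Conditions: NIS (1.2 equiv), DMF, 50 °C, dark
Reagents that add atoms: N-iodosuccinimide, O=C1CCC(=O)N1I
Why: Electrophilic aromatic iodination of a 5,7-dialkoxychromone; C8'' is activated by O7'' and O1'' (ortho) and O5'' (para) and is less crowded than C6'', which lies between two benzyloxy groups. With O5'' alkylated no phenoxide can direct iodine to C6'', and the benzyl and anisyl rings are far less nucleophilic.

Step 3
Reactants: 5 methyl 3-bromo-4-hydroxybenzoate; 2 benzyl bromide
Product: 6 methyl 4-(benzyloxy)-3-bromobenzoate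
Conditions: BnBr (1.1 equiv), K2CO3, acetone, reflux
Reagents that add atoms: none
Why: Williamson etherification of an acidic phenol (para ester, ortho bromine); the ester is untouched by carbonate in acetone.

Step 4
Reactants: 6 methyl 4-(benzyloxy)-3-bromobenzoate
Product: 7 methyl 4-(benzyloxy)-3-(4,4,5,5-tetramethyl-1,3,2-dioxaborolan-2-yl)benzoate
Conditions: B2pin2, PdCl2(dppf) (3 mol %), KOAc, 1,4-dioxane, 90 °C
Reagents that add atoms: bis(pinacolato)diboron, CC1(C)OB(OC1(C)C)B1OC(C)(C)C(C)(C)O1
Why: Miyaura borylation of an aryl bromide; the weak acetate base prevents the boronate from coupling with unreacted bromide, and the ester and benzyl ether are inert.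

Step 5
Reactants: 4 5,7-bis(benzyloxy)-8-iodo-2-(4-methoxyphenyl)-4H-chromen-4-one; 7 methyl 4-(benzyloxy)-3-(4,4,5,5-tetramethyl-1,3,2-dioxaborolan-2-yl)benzoate
Product: 8 methyl 4-(benzyloxy)-3-[5,7-bis(benzyloxy)-2-(4-methoxyphenyl)-4-oxo-4H-chromen-8-yl]benzoate
Conditions: Pd(OAc)2 (5 mol %), SPhos (10 mol %), K3PO4, toluene/H2O 10:1, 90 °C
Reagents that add atoms: none
Why: Suzuki–Miyaura coupling; the bulky dialkylbiarylphosphine supports oxidative addition into the hindered iodide and reductive elimination to a tri-ortho-substituted biaryl. Phosphate in a mostly organic medium leaves the methyl ester and the pyranone intact.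

Step 6
Reactants: 8 methyl 4-(benzyloxy)-3-[5,7-bis(benzyloxy)-2-(4-methoxyphenyl)-4-oxo-4H-chromen-8-yl]benzoate
Product: 9 4-(benzyloxy)-3-[5,7-bis(benzyloxy)-2-(4-methoxyphenyl)-4-oxo-4H-chromen-8-yl]benzoic acid
Conditions: LiOH·H2O (3 equiv), THF/MeOH/H2O 3:1:1, 40 °C; then 1 M HCl, 0 °C, to pH 3
Reagents that add atoms: lithium hydroxide, [Li+].[OH-]
Why: Saponification of a methyl benzoate by acyl–oxygen cleavage; the 4-pyranone is a vinylogous ester within an aromatic system and should resist dilute LiOH at 40 °C. The brief cold acidification spares the benzyl ethers.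

Step 7
Reactants: 10 2',6'-dihydroxy-4'-methoxyacetophenone; 2 benzyl bromide
Product: 11 1-[2-(benzyloxy)-6-hydroxy-4-methoxyphenyl]ethan-1-one
Conditions: BnBr (1.0 equiv), K2CO3 (1.1 equiv), acetone, reflux
Reagents that add atoms: none
Why: Mono-Williamson etherification; the two hydroxyls are equivalent, so only one mono-ether can form, and the remaining OH is deactivated by its hydrogen bond to the ketone, which with one equivalent of halide should hold back the second alkylation.

Step 8
Reactants: 11 1-[2-(benzyloxy)-6-hydroxy-4-methoxyphenyl]ethan-1-one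
Product: 12 1-[2-(benzyloxy)-6-hydroxy-4-methoxyphenyl]-2-bromoethan-1-one
Conditions: CuBr2 (2.0 equiv), EtOAc/CHCl3 1:1, reflux
Reagents that add atoms: CuBr2, [Cu+2].[Br-].[Br-]
Why: α-Bromination of an aryl methyl ketone with CuBr2; bromine is passed to the copper-bound enol in a heterogeneous medium free of Br2, which favours the methyl group over the nucleus, and the HBr formed leaves with the refluxing solvent.

Step 9
Reactants: 12 1-[2-(benzyloxy)-6-hydroxy-4-methoxyphenyl]-2-bromoethan-1-one
Product: 14 1-[2-(benzyloxy)-6-hydroxy-4-methoxyphenyl]-2-(triphenylphosphoranylidene)ethan-1-one (the hydroxy ylide), via phosphonium bromide 13 (not isolated)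
Conditions: PPh3 (1.05 equiv), toluene, rt; then aq. Na2CO3, CH2Cl2, rt
Reagents that add atoms: triphenylphosphine, c1ccc(cc1)P(c1ccccc1)c1ccccc1
Why: SN2 quaternisation of a primary α-bromoketone, then deprotonation of the acidic phenacylphosphonium CH2 by carbonate to the acyl-stabilised ylide, whose phenol stays hydrogen-bonded to the ylide carbonyl. No base is present while the bromide is intact, so the ortho phenol cannot close to a benzofuranone.

Step 10
Reactants: 9 4-(benzyloxy)-3-[5,7-bis(benzyloxy)-2-(4-methoxyphenyl)-4-oxo-4H-chromen-8-yl]benzoic acid; 14 1-[2-(benzyloxy)-6-hydroxy-4-methoxyphenyl]-2-(triphenylphosphoranylidene)ethan-1-one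
Product: 16 3-(benzyloxy)-5-methoxy-2-[(triphenylphosphoranylidene)acetyl]phenyl 4-(benzyloxy)-3-[5,7-bis(benzyloxy)-2-(4-methoxyphenyl)-4-oxo-4H-chromen-8-yl]benzoate (the O-aroyl ylide), via acid chloride 15 (not isolated)
Conditions: (COCl)2, cat. DMF, CH2Cl2, 0 °C to rt, evaporate; then 14, pyridine, cat. DMAP, CH2Cl2, 0 °C to rt; aq. NaHCO3 wash
Reagents that add atoms: oxalyl chloride, ClC(=O)C(=O)Cl (its chlorine is carried by intermediate 15 only; product 16 holds no atom from it)
Why: Acid chloride formation by Vilsmeier-type activation, then O-acylation of the phenol through the acylpyridinium ion; the hard phenolic oxygen should outrun the delocalised ylide carbon under pyridine/DMAP, and the benzyl ether blocks the other ortho oxygen. The bicarbonate wash returns any protonated ylide to 16, and keeping the mixture at or below rt keeps the Wittig closure from starting unevenly.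

Step 11
Reactants: 16 3-(benzyloxy)-5-methoxy-2-[(triphenylphosphoranylidene)acetyl]phenyl 4-(benzyloxy)-3-[5,7-bis(benzyloxy)-2-(4-methoxyphenyl)-4-oxo-4H-chromen-8-yl]benzoate
Product: 17 5-(benzyloxy)-2-{4-(benzyloxy)-3-[5,7-bis(benzyloxy)-2-(4-methoxyphenyl)-4-oxo-4H-chromen-8-yl]phenyl}-7-methoxy-4H-chromen-4-one (5,4',5'',7''-tetra-O-benzylputraflavone)
Conditions: dry toluene, reflux (110 °C), N2
Reagents that add atoms: none
Why: The ylide carbon C3 adds to the aryl ester carbonyl C2, which the ortho arrangement holds five bonds away, and the resulting betaine/oxaphosphetane collapses by cycloreversion to the C2=C3 double bond and Ph3PO. The closest known reaction type is the intramolecular Wittig olefination of the ester carbonyl in O-acylated (2-hydroxyphenacylidene)triphenylphosphoranes, which gives chromones and flavones on heating in toluene. Ring C closes in a favoured 6-exo-trig mode (6-(enolendo)-exo-trig with respect to the ylide enolate), the carbonyl oxygen lying outside the forming ring. An ester is normally too weak an electrophile for a stabilised ylide, but here it is an activated aryl ester, the attack is intramolecular, and formation of the aromatic 4-pyranone and of the P=O bond supplies the driving force. No stereocentre is formed. The step needs closure on the ester carbonyl only and a single mode of cyclisation: the benzyl ether on the other ortho oxygen leaves one ester and one closing oxygen, the C4'' carbonyl of the finished chromone is an unreactive vinylogous ester out of reach, and the absence of any free OH means nothing can protonate the ylide. Because the medium is neutral, aprotic and dry, there is no enolate to trigger O-to-C acyl migration, no acid to move the aryl group from C8'' to C6'' and no water to hydrolyse the ester.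

Step 12
Reactants: 17 5,4',5'',7''-tetra-O-benzylputraflavone
Product: 18 putraflavone (8-[2-hydroxy-5-(5-hydroxy-7-methoxy-4-oxo-4H-chromen-2-yl)phenyl]-5,7-dihydroxy-2-(4-methoxyphenyl)-4H-chromen-4-one)
Conditions: H2 (1 atm), 10% Pd/C, THF/MeOH 1:1, rt; filter through Celite
Reagents that add atoms: none
Why: Hydrogenolysis of four benzylic C–O bonds; the pyranone C2=C3 bonds belong to vinylogous esters of aromatic character and the methyl ethers are inert to H2 on palladium at rt and 1 atm. The neutral medium excludes acid-induced migration of the C8'' aryl group.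

## Compound list

1 | acacetin (5,7-dihydroxy-2-(4-methoxyphenyl)-4H-chromen-4-one) | COc1ccc(cc1)-c1cc(=O)c2c(O)cc(O)cc2o1 | starting material
2 | benzyl bromide | BrCc1ccccc1 | starting material
3 | 5,7-bis(benzyloxy)-2-(4-methoxyphenyl)-4H-chromen-4-one | COc1ccc(cc1)-c1cc(=O)c2c(OCc3ccccc3)cc(OCc3ccccc3)cc2o1 | intermediate
4 | 5,7-bis(benzyloxy)-8-iodo-2-(4-methoxyphenyl)-4H-chromen-4-one | COc1ccc(cc1)-c1cc(=O)c2c(OCc3ccccc3)cc(OCc3ccccc3)c(I)c2o1 | intermediate
5 | methyl 3-bromo-4-hydroxybenzoate | COC(=O)c1ccc(O)c(Br)c1 | starting material
6 | methyl 4-(benzyloxy)-3-bromobenzoate | COC(=O)c1ccc(OCc2ccccc2)c(Br)c1 | intermediate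
7 | methyl 4-(benzyloxy)-3-(4,4,5,5-tetramethyl-1,3,2-dioxaborolan-2-yl)benzoate | COC(=O)c1ccc(OCc2ccccc2)c(c1)B1OC(C)(C)C(C)(C)O1 | intermediate
8 | methyl 4-(benzyloxy)-3-[5,7-bis(benzyloxy)-2-(4-methoxyphenyl)-4-oxo-4H-chromen-8-yl]benzoate | COC(=O)c1ccc(OCc2ccccc2)c(c1)-c1c(OCc2ccccc2)cc(OCc2ccccc2)c2c(=O)cc(oc12)-c1ccc(OC)cc1 | intermediate
9 | 4-(benzyloxy)-3-[5,7-bis(benzyloxy)-2-(4-methoxyphenyl)-4-oxo-4H-chromen-8-yl]benzoic acid | OC(=O)c1ccc(OCc2ccccc2)c(c1)-c1c(OCc2ccccc2)cc(OCc2ccccc2)c2c(=O)cc(oc12)-c1ccc(OC)cc1 | intermediate
10 | 2',6'-dihydroxy-4'-methoxyacetophenone | CC(=O)c1c(O)cc(OC)cc1O | starting material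
11 | 1-[2-(benzyloxy)-6-hydroxy-4-methoxyphenyl]ethan-1-one | CC(=O)c1c(O)cc(OC)cc1OCc1ccccc1 | intermediate
12 | 1-[2-(benzyloxy)-6-hydroxy-4-methoxyphenyl]-2-bromoethan-1-one | O=C(CBr)c1c(O)cc(OC)cc1OCc1ccccc1 | intermediate
13 | {2-[2-(benzyloxy)-6-hydroxy-4-methoxyphenyl]-2-oxoethyl}triphenylphosphonium bromide | COc1cc(O)c(C(=O)C[P+](c2ccccc2)(c2ccccc2)c2ccccc2)c(OCc2ccccc2)c1.[Br-] | intermediate
14 | 1-[2-(benzyloxy)-6-hydroxy-4-methoxyphenyl]-2-(triphenylphosphoranylidene)ethan-1-one | COc1cc(O)c(C(=O)C=P(c2ccccc2)(c2ccccc2)c2ccccc2)c(OCc2ccccc2)c1 | intermediate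
15 | 4-(benzyloxy)-3-[5,7-bis(benzyloxy)-2-(4-methoxyphenyl)-4-oxo-4H-chromen-8-yl]benzoyl chloride | ClC(=O)c1ccc(OCc2ccccc2)c(c1)-c1c(OCc2ccccc2)cc(OCc2ccccc2)c2c(=O)cc(oc12)-c1ccc(OC)cc1 | intermediate
16 | 3-(benzyloxy)-5-methoxy-2-[(triphenylphosphoranylidene)acetyl]phenyl 4-(benzyloxy)-3-[5,7-bis(benzyloxy)-2-(4-methoxyphenyl)-4-oxo-4H-chromen-8-yl]benzoate | COc1cc(OCc2ccccc2)c(C(=O)C=P(c2ccccc2)(c2ccccc2)c2ccccc2)c(OC(=O)c2ccc(OCc3ccccc3)c(c2)-c2c(OCc3ccccc3)cc(OCc3ccccc3)c3c(=O)cc(oc23)-c2ccc(OC)cc2)c1 | intermediate
17 | 5,4',5'',7''-tetra-O-benzylputraflavone | COc1ccc(cc1)-c1cc(=O)c2c(OCc3ccccc3)cc(OCc3ccccc3)c(c2o1)-c1cc(ccc1OCc1ccccc1)-c1cc(=O)c2c(OCc3ccccc3)cc(OC)cc2o1 | intermediate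
18 | putraflavone | COc1ccc(-c2cc(=O)c3c(O)cc(O)c(-c4cc(-c5cc(=O)c6c(O)cc(OC)cc6o5)ccc4O)c3o2)cc1 | target

## Step count and least certain steps

Total: 12 steps. Longest linear sequence: 7 steps (steps 1, 2, 5, 6, 10, 11, 12 from 1; equally steps 3, 4, 5, 6, 10, 11, 12 from 5). The ylide branch (steps 7 to 9) joins at step 10.

Step 11 (key step). The closure may be slow, because the acyl ylide is flanked by two ortho substituents and the ester carbonyl is a weak electrophile. Prolonged heating could then let intermolecular acyl transfer between two ylide molecules, or hydrolysis of the ester by traces of water, compete. The fallback forms the same C2–C3 bond by enolate acylation. It sets out from 11 and from 9 (as its chloride 15). Phenol 11 is converted with LiN(SiMe3)2 (3.5 equiv, THF, −78 °C) into its phenoxide–enolate dianion, which is C-acylated by 15 to the 1,3-diketone 1-[2-(benzyloxy)-6-hydroxy-4-methoxyphenyl]-3-{4-(benzyloxy)-3-[5,7-bis(benzyloxy)-2-(4-methoxyphenyl)-4-oxo-4H-chromen-8-yl]phenyl}propane-1,3-dione F1. Cyclodehydration with catalytic TsOH in toluene at 80 °C then closes ring C, and the route is rejoined at 17. Since O5'' is still benzylated at that stage, the acid cannot move the C8'' aryl group.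

Step 10. Acylation may go astray: attack at the ylide carbon or at the ylide enolate oxygen, or protonation of the ylide by the HCl set free, would each divert or stall the esterification. The fallback reverses the order, so that acylation meets no ylide. It sets out from 11 and from 9 (as 15). Pyridine/DMAP esterification gives 2-acetyl-3-(benzyloxy)-5-methoxyphenyl 4-(benzyloxy)-3-[5,7-bis(benzyloxy)-2-(4-methoxyphenyl)-4-oxo-4H-chromen-8-yl]benzoate F2. CuBr2 in EtOAc/CHCl3 brominates its acetyl group to the bromoacetyl ester F3; the nucleus is now less electron-rich than in 11, but attack at C6'' of ring D would have to be watched. PPh3 gives the phosphonium bromide F4, and aqueous NaHCO3 releases the ylide, rejoining the route at 16.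

Step 8. Bromination could drift from the methyl group to the very electron-rich nucleus. HBr could also loosen the ortho benzyl ether, and the bromoketone could cyclise onto its free ortho phenol during work-up. The fallback fixes the site by pre-forming the enol. It sets out from 11. TMSOTf/Et3N (2.5 equiv, CH2Cl2, 0 °C) gives the bis-silyl compound {[1-(2-(benzyloxy)-4-methoxy-6-[(trimethylsilyl)oxy]phenyl)ethenyl]oxy}trimethylsilane F5. NBS in THF at −78 °C brominates the enol silane, which is far more nucleophilic than the arene, and a mildly acidic aqueous work-up removes the aryl silyl ether, rejoining the route at 12.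

Step 5. Transmetalation and reductive elimination at a tri-ortho-substituted biaryl may be slow, so that protodeboronation of 7 in the aqueous base or reductive loss of iodine from 4 takes over. The fallback replaces boron and aqueous base by tin under anhydrous neutral conditions. It sets out from 6. Stannylation with (Bu3Sn)2 and Pd(PPh3)4 in toluene at 110 °C gives methyl 4-(benzyloxy)-3-(tributylstannyl)benzoate F6. Stille coupling of F6 with 4 (Pd(PPh3)4, CuI, CsF, DMF, 60 °C) rejoins the route at 8.

Step 12. Hydrogenolysis may stop short, through precipitation of partly debenzylated material or poisoning of the catalyst by phosphorus residues from step 11, or it may run on into reduction of a pyranone C2=C3 bond. The fallback is non-reductive. It sets out from 17: BCl3 with pentamethylbenzene as benzyl cation scavenger in CH2Cl2 at −78 °C cleaves the four benzyl ethers, while the two methyl ethers are not peri to a carbonyl and should remain, and the route is rejoined at 18. This fallback makes no new compound (F0).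

## Further compounds

F1 | step 11 | 1-[2-(benzyloxy)-6-hydroxy-4-methoxyphenyl]-3-{4-(benzyloxy)-3-[5,7-bis(benzyloxy)-2-(4-methoxyphenyl)-4-oxo-4H-chromen-8-yl]phenyl}propane-1,3-dione | COc1cc(O)c(C(=O)CC(=O)c2ccc(OCc3ccccc3)c(c2)-c2c(OCc3ccccc3)cc(OCc3ccccc3)c3c(=O)cc(oc23)-c2ccc(OC)cc2)c(OCc2ccccc2)c1
F2 | step 10 | 2-acetyl-3-(benzyloxy)-5-methoxyphenyl 4-(benzyloxy)-3-[5,7-bis(benzyloxy)-2-(4-methoxyphenyl)-4-oxo-4H-chromen-8-yl]benzoate | CC(=O)c1c(OCc2ccccc2)cc(OC)cc1OC(=O)c1ccc(OCc2ccccc2)c(c1)-c1c(OCc2ccccc2)cc(OCc2ccccc2)c2c(=O)cc(oc12)-c1ccc(OC)cc1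
F3 | step 10 | 3-(benzyloxy)-2-(bromoacetyl)-5-methoxyphenyl 4-(benzyloxy)-3-[5,7-bis(benzyloxy)-2-(4-methoxyphenyl)-4-oxo-4H-chromen-8-yl]benzoate | BrCC(=O)c1c(OCc2ccccc2)cc(OC)cc1OC(=O)c1ccc(OCc2ccccc2)c(c1)-c1c(OCc2ccccc2)cc(OCc2ccccc2)c2c(=O)cc(oc12)-c1ccc(OC)cc1
F4 | step 10 | {2-[2-(benzyloxy)-6-({4-(benzyloxy)-3-[5,7-bis(benzyloxy)-2-(4-methoxyphenyl)-4-oxo-4H-chromen-8-yl]benzoyl}oxy)-4-methoxyphenyl]-2-oxoethyl}triphenylphosphonium bromide | COc1cc(OCc2ccccc2)c(C(=O)C[P+](c2ccccc2)(c2ccccc2)c2ccccc2)c(OC(=O)c2ccc(OCc3ccccc3)c(c2)-c2c(OCc3ccccc3)cc(OCc3ccccc3)c3c(=O)cc(oc23)-c2ccc(OC)cc2)c1.[Br-]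
F5 | step 8 | {[1-(2-(benzyloxy)-4-methoxy-6-[(trimethylsilyl)oxy]phenyl)ethenyl]oxy}trimethylsilane | C=C(O[Si](C)(C)C)c1c(O[Si](C)(C)C)cc(OC)cc1OCc1ccccc1
F6 | step 5 | methyl 4-(benzyloxy)-3-(tributylstannyl)benzoate | COC(=O)c1ccc(OCc2ccccc2)c(c1)[Sn](CCCC)(CCCC)CCCC
F0 | step 12 | none | none
A1 | alternative 1 | 3-ethoxycyclobut-2-en-1-one | CCOC1=CC(=O)C1
A2 | alternative 1 | triisopropyl({[2-(benzyloxy)-5-(1,3-dioxolan-2-yl)phenyl]ethynyl}oxy)silane | CC(C)[Si](OC#Cc1cc(ccc1OCc1ccccc1)C1OCCO1)(C(C)C)C(C)C
A3 | alternative 1 | 2-[2-benzyloxy-5-(1,3-dioxolan-2-yl)phenyl]-5-ethoxy-3-(triisopropylsilyloxy)phenol | CCOc1cc(O)c(c(O[Si](C(C)C)(C(C)C)C(C)C)c1)-c1cc(ccc1OCc1ccccc1)C1OCCO1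
A4 | alternative 2 | 5,7-bis(benzyloxy)-8-[(1Z,3E)-2-(tert-butyldimethylsilyloxy)-4-methoxybuta-1,3-dien-1-yl]-2-(4-methoxyphenyl)-4H-chromen-4-one | CO/C=C/C(O[Si](C)(C)C(C)(C)C)=C/c1c(OCc2ccccc2)cc(OCc2ccccc2)c2c(=O)cc(oc12)-c1ccc(OC)cc1
A5 | alternative 2 | methyl propiolate | COC(=O)C#C
A6 | alternative 2 | methyl 3-(5,7-dibenzyloxy-4'-methoxyflavon-8-yl)-4-hydroxybenzoate | COC(=O)c1ccc(O)c(c1)-c1c(OCc2ccccc2)cc(OCc2ccccc2)c2c(=O)cc(oc12)-c1ccc(OC)cc1
A7 | alternative 3 | (2Z)-3-{2-[2-(benzyloxy)-5-(5,7-dimethoxy-4-oxo-4H-chromen-2-yl)phenyl]-3-hydroxy-5-methoxyphenoxy}-3-(4-methoxyphenyl)prop-2-enoic acid | OC(=O)/C=C(\Oc1cc(OC)cc(O)c1-c1cc(ccc1OCc1ccccc1)-c1cc(=O)c2c(OC)cc(OC)cc2o1)c1ccc(OC)cc1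
A8 | alternative 3 | 5,5''-di-O-methyl-4'-O-benzylputraflavone | COc1ccc(cc1)-c1cc(=O)c2c(OC)cc(O)c(c2o1)-c1cc(ccc1OCc1ccccc1)-c1cc(=O)c2c(OC)cc(OC)cc2o1
A9 | alternative 3 | 2-[2-(benzyloxy)-5-(5,7-dimethoxy-4-oxo-4H-chromen-2-yl)phenyl]-5-methoxybenzene-1,3-diol | COc1cc(O)c(c(O)c1)-c1cc(ccc1OCc1ccccc1)-c1cc(=O)c2c(OC)cc(OC)cc2o1
A10 | alternative 3 | methyl 3-(4-methoxyphenyl)prop-2-ynoate | COC(=O)C#Cc1ccc(OC)cc1
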